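Double the catalyst and ask what the rate does.

| setting | summer | dusk | spring | autumn |
|---|---|---|---|---|
| substrate | 0.200 M | 0.120 M | 0.200 M | 0.200 M |
| partner | 0.160 M | 0.0800 M | 0.160 M | 0.160 M |
| free catalyst | 0.0100 M | 0.0100 M | 0.0200 M | 0.0100 M |
| time |  |  |  | 19 h |

| run | time / h | [target] / M |
|---|---|---|
| summer run | 0.11 | 0.0345 |
| summer run | 0.35 | 0.0750 |
| summer run | 0.67 | 0.1043 |
| summer run | 1.1 | 0.1262 |
| summer run | 1.5 | 0.1378 |
| summer run | 2.0 | 0.1466 |
| summer run | 2.6 | 0.1502 |
| summer run | 3.2 | 0.1532 |
| dusk run | 0.11 | 0.0121 |
| dusk run | 0.35 | 0.0282 |
| dusk run | 0.67 | 0.0450 |
| dusk run | 1.1 | 0.0570 |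
| dusk run | 1.5 | 0.0632 |
| dusk run | 2.0 | 0.0691 |
| dusk run | 2.6 | 0.0724 |
| dusk run | 3.2 | 0.0762 |
| spring run | 0.11 | 0.0477 |
| spring run | 0.35 | 0.1012 |
| spring run | 0.67 | 0.1273 |
| spring run | 1.1 | 0.1466 |
| spring run | 1.5 | 0.1513 |
| spring run | 2.0 | 0.1545 |
| spring run | 2.6 | 0.1582 |
| spring run | 3.2 | 0.1599 |

(scatter of a reading: 0.001 M)

1. how the opening rate goes with [free catalyst] round the charge of the summer run: the exponent of the rate at two percent of substrate gone to target
2. the dusk run starts with 0.0800 M less of substrate and of partner than the summer run, and with no target. Compared where both hold the same amount of substrate, once fifteen percent of what the dusk run was charged with has turned into target, is the dusk run faster, slower or alike (within a tenth)?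
3. target in the autumn run at 19 h, as a share of the substrate charged

- Overall: substrate + partner -> target, with free catalyst as catalyst.
- Constant volume, constant temperature.
- Readings of a species count what is bound in complexes too.
- An order is taken over about fifteen percent of the charge, up and down.

Our reckoning needs a clock that can be read off a single point. If the rate goes as substrate times partner, take the logarithm of the fraction of substrate left over the fraction of partner left, partner being the limiting reagent. That clock grows in step with time, with a slope equal to the rate constant times the excess of substrate. The summer and spring runs have the same charge of substrate and partner, so at one time their clocks compare rate constants directly. At the first reading the summer clock stands at 0.0535 and the spring clock at 0.0815.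

Their ratio, 1.52, is what we carry: the doubling gain, the factor by which twice the free catalyst speeds the clock. Two extreme flasks mark the scale. If every turnover passes through free catalyst and the rate goes in plain proportion to the catalyst charged, the gain is 2 and the exponent 1. If no turnover does, the gain is 1 and the exponent 0, and that is our zero. The reading stands between them, above the one and below the other, so the clock does not go in plain proportion to the catalyst charged. The logarithm of the gain to base 2 gives our exponent, 0.607, read from one pair of readings, so its second digit is loose.

The forecast puts the exponent at 0.75, between 0.55 and 0.95, “though it is poorly defined”, which is above our reckoning; it calls the dusk run alike and gives the autumn run 80%, between 78.5% and 80%.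

The flask gives an exponent of 0.61, a dusk run that is alike, and 80.0% in the autumn run.

    free catalyst + substrate ⇌ catalyst-substrate complex, settled at all times (9.510 M⁻¹)
    catalyst-substrate complex + partner ⇌ ternary complex, settled at all times (0.8350 M⁻¹)
    ternary complex → target + free catalyst (277.9 h⁻¹)
    free catalyst + impurity → spent catalyst
    substrate + partner → target (7.056 M⁻¹ h⁻¹)

Our gain of 1.52, read as an exponent of 0.607, stands beside the 0.61 of the flask. The exponent stands this low because substrate and partner also turn into target without catalyst: the same flask without that step gives 1.7, above the proportional exponent of 1. The gain also carries over to time. The summer run reaches a quarter of its substrate as target at 0.191 h; dividing by the gain gives 0.126 h for the spring run, which reached that mark at 0.117 h.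

The runs are simulated with constants of no real substance, noise included.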